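**Retrosynthetic overview**
1. Target 15 ⇐ keto ester 13 by one-pot MOM removal and enol-lactonisation; the pyranone ring is the only ring made, and it is made last.
2. 13 ⇐ sp2–sp3 Negishi coupling of aryl bromide 11 (lower half) with benzylic zinc reagent 12 (upper half); the position of Br fixes the diarylmethane bond at C5.
3. 11 ⇐ ring bromination, then lateral lithiation/Weinreb acylation of toluate 3. 12 ⇐ lateral lithiation/chlorination/methanolysis, ester reduction, chlorination and Zn insertion from the same toluate 3.
4. 3 ⇐ methyl orsellinate 1: the chelated 2-OH lets the 4-OH be MOM-protected first and the 2-OH be methylated second.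
5. Ring order: both benzene rings are bought in 1; the isocoumarin lactone ring is closed in the final step.

Assumption: the target has no stereocentre or other stereogenic element, so "single enantiomer" means the achiral compound itself and no stereocontrol is needed.
Assumption: MOMCl, MeI, NaOMe, SOCl2, NBS and N-methoxy-N-methylacetamide are treated as reagents and are not numbered.

Step 1
Reactants: 1 methyl 2,4-dihydroxy-6-methylbenzoate (methyl orsellinate)
Product: 2 methyl 2-hydroxy-4-(methoxymethoxy)-6-methylbenzoate
Conditions: MOMCl (1.1 eq), i-Pr2NEt, CH2Cl2, 0 °C → rt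
Reagents that add atoms: chloromethyl methyl ether, COCCl
Why: Chemoselective O-alkylation (MOM protection) of the free 4-OH, because the 2-OH is hydrogen-bonded to the ester carbonyl and much less nucleophilic.

Step 2
Reactants: 2 methyl 2-hydroxy-4-(methoxymethoxy)-6-methylbenzoate
Product: 3 methyl 2-methoxy-4-(methoxymethoxy)-6-methylbenzoate
Conditions: MeI, K2CO3, DMF, 40 °C
Reagents that add atoms: iodomethane, CI
Why: Williamson O-methylation of the remaining chelated phenol under forcing but MOM-compatible basic conditions, which completes the OMe/OH differentiation needed in both rings.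

Step 3
Reactants: 3 methyl 2-methoxy-4-(methoxymethoxy)-6-methylbenzoate
Product: 6 methyl 2-methoxy-4-(methoxymethoxy)-6-(methoxymethyl)benzoate, via lateral lithium species 4 (not isolated), via benzylic chloride 5 (not isolated)
Conditions: LDA (1.15 eq), THF, −78 °C; cannulate into C2Cl6 (1.5 eq), THF, −78 °C; then NaOMe/MeOH, −78 °C → rt
Reagents that add atoms: sodium methoxide, [Na+].[O-]C
Why: Lateral (benzylic) lithiation ortho to the ester gives a vinylogous ester enolate that is chlorinated on carbon by hexachloroethane, and methoxide then displaces the primary benzylic chloride (SN2, Williamson); the anionic route avoids the nuclear bromination that radical NBS conditions risk on this electron-rich ring.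

Step 4
Reactants: 6 methyl 2-methoxy-4-(methoxymethoxy)-6-(methoxymethyl)benzoate
Product: 7 [2-methoxy-4-(methoxymethoxy)-6-(methoxymethyl)phenyl]methanol
Conditions: LiAlH4, THF, 0 °C → rt; Fieser (basic) work-up
Reagents that add atoms: none
Why: LiAlH4 ester reduction reaches even this di-ortho-substituted benzoate, and the basic work-up protects the acid-labile electron-rich benzylic alcohol and the MOM ether.

Step 5
Reactants: 7 [2-methoxy-4-(methoxymethoxy)-6-(methoxymethyl)phenyl]methanol
Product: 8 2-(chloromethyl)-1-methoxy-5-(methoxymethoxy)-3-(methoxymethyl)benzene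
Conditions: SOCl2 (1.2 eq), i-Pr2NEt (1.5 eq), CH2Cl2, −20 → 0 °C; cold NaHCO3 wash; used crude at once
Reagents that add atoms: thionyl chloride, O=S(Cl)Cl
Why: Deoxychlorination via the chlorosulfite is very fast for this p-alkoxybenzylic alcohol, and the hindered amine traps HCl so the MOM group survives and the reactive chloride is not quaternised.

Step 6
Reactants: 3 methyl 2-methoxy-4-(methoxymethoxy)-6-methylbenzoate
Product: 9 methyl 3-bromo-6-methoxy-4-(methoxymethoxy)-2-methylbenzoate
Conditions: NBS (1.05 eq), MeCN, 0 °C → rt, dark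
Reagents that add atoms: N-bromosuccinimide, O=C1CCC(=O)N1Br
Why: Electrophilic aromatic bromination goes para to the OMe and ortho to the OMOM group (between OMOM and CH3), because the only other free site lies shielded between two alkoxy groups.

Step 7
Reactants: 9 methyl 3-bromo-6-methoxy-4-(methoxymethoxy)-2-methylbenzoate
Product: 11 methyl 3-bromo-6-methoxy-4-(methoxymethoxy)-2-(2-oxopropyl)benzoate, via lateral lithium species 10 (not isolated)
Conditions: LDA (1.2 eq), THF, −78 °C; MeC(O)N(OMe)Me (1.5 eq), −78 → −40 °C; aq. NH4Cl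
Reagents that add atoms: N-methoxy-N-methylacetamide, CC(=O)N(C)OC
Why: Lateral lithiation of the o-toluate followed by Weinreb ketone synthesis; the chelated tetrahedral adduct prevents over-addition, and the aryl bromide, which has no ortho hydrogen, is inert to LDA.

Step 8
Reactants: 8 2-(chloromethyl)-1-methoxy-5-(methoxymethoxy)-3-(methoxymethyl)benzene; 11 methyl 3-bromo-6-methoxy-4-(methoxymethoxy)-2-(2-oxopropyl)benzoate
Product: 13 methyl 6-methoxy-3-{[2-methoxy-4-(methoxymethoxy)-6-(methoxymethyl)phenyl]methyl}-4-(methoxymethoxy)-2-(2-oxopropyl)benzoate, via benzylic zinc chloride 12 (not isolated)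
Conditions: 8 (1.4 eq), Zn dust, LiCl, THF, 25 °C; then 11, Pd(OAc)2 (2 mol %), SPhos (4 mol %), THF, 25 → 50 °C
Reagents that add atoms: none
Why: LiCl-mediated zinc insertion into the benzylic chloride followed by Negishi sp3–sp2 cross-coupling; the mild organozinc tolerates ester, ketone and acetals, and Pd/SPhos handles the di-ortho-substituted bromide, so the CH2 bridge is placed at the brominated carbon only.

Step 9
Reactants: 13 methyl 6-methoxy-3-{[2-methoxy-4-(methoxymethoxy)-6-(methoxymethyl)phenyl]methyl}-4-(methoxymethoxy)-2-(2-oxopropyl)benzoate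
Product: 15 6-hydroxy-5-{[4-hydroxy-2-methoxy-6-(methoxymethyl)phenyl]methyl}-8-methoxy-3-methyl-1H-isochromen-1-one, via bisphenol keto ester 14 (not isolated)
Conditions: 3 M HCl in MeOH, 50 °C; evaporate; TFA/CH2Cl2 (1:4), rt
Reagents that add atoms: none
Why: Acid-catalysed acetal exchange removes both MOM groups as the methanol acetal of formaldehyde (methanol solvent also makes any exchange at the ArCH2OMe ether degenerate), and the anhydrous acid then drives enol-lactonisation of the 2-(2-oxopropyl)benzoate to the isocoumarin.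

**Compound list**
1 | methyl 2,4-dihydroxy-6-methylbenzoate | COC(=O)c1c(C)cc(O)cc1O | starting material
2 | methyl 2-hydroxy-4-(methoxymethoxy)-6-methylbenzoate | COC(=O)c1c(C)cc(OCOC)cc1O | intermediate
3 | methyl 2-methoxy-4-(methoxymethoxy)-6-methylbenzoate | COC(=O)c1c(C)cc(OCOC)cc1OC | intermediate
4 | methyl 2-(lithiomethyl)-6-methoxy-4-(methoxymethoxy)benzoate | [Li]Cc1cc(OCOC)cc(OC)c1C(=O)OC | intermediate
5 | methyl 2-(chloromethyl)-6-methoxy-4-(methoxymethoxy)benzoate | COC(=O)c1c(CCl)cc(OCOC)cc1OC | intermediate
6 | methyl 2-methoxy-4-(methoxymethoxy)-6-(methoxymethyl)benzoate | COC(=O)c1c(COC)cc(OCOC)cc1OC | intermediate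
7 | [2-methoxy-4-(methoxymethoxy)-6-(methoxymethyl)phenyl]methanol | OCc1c(COC)cc(OCOC)cc1OC | intermediate
8 | 2-(chloromethyl)-1-methoxy-5-(methoxymethoxy)-3-(methoxymethyl)benzene | ClCc1c(COC)cc(OCOC)cc1OC | intermediate
9 | methyl 3-bromo-6-methoxy-4-(methoxymethoxy)-2-methylbenzoate | COC(=O)c1c(C)c(Br)c(OCOC)cc1OC | intermediate
10 | methyl 3-bromo-2-(lithiomethyl)-6-methoxy-4-(methoxymethoxy)benzoate | [Li]Cc1c(Br)c(OCOC)cc(OC)c1C(=O)OC | intermediate
11 | methyl 3-bromo-6-methoxy-4-(methoxymethoxy)-2-(2-oxopropyl)benzoate | COC(=O)c1c(CC(C)=O)c(Br)c(OCOC)cc1OC | intermediate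
12 | {[2-methoxy-4-(methoxymethoxy)-6-(methoxymethyl)phenyl]methyl}zinc chloride | Cl[Zn]Cc1c(COC)cc(OCOC)cc1OC | intermediate
13 | methyl 6-methoxy-3-{[2-methoxy-4-(methoxymethoxy)-6-(methoxymethyl)phenyl]methyl}-4-(methoxymethoxy)-2-(2-oxopropyl)benzoate | COC(=O)c1c(CC(C)=O)c(Cc2c(COC)cc(OCOC)cc2OC)c(OCOC)cc1OC | intermediate
14 | methyl 4-hydroxy-3-{[4-hydroxy-2-methoxy-6-(methoxymethyl)phenyl]methyl}-6-methoxy-2-(2-oxopropyl)benzoate | COC(=O)c1c(CC(C)=O)c(Cc2c(COC)cc(O)cc2OC)c(O)cc1OC | intermediate
15 | 6-hydroxy-5-{[4-hydroxy-2-methoxy-6-(methoxymethyl)phenyl]methyl}-8-methoxy-3-methyl-1H-isochromen-1-one | COCc1cc(O)cc(OC)c1Cc1c(O)cc(OC)c2c(=O)oc(C)cc12 | target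

**Totals**
Total step count: 9.
Longest linear sequence: 7 steps (steps 1, 2, 3, 4, 5, 8, 9); the lower-half branch is 6 steps (1, 2, 6, 7, 8, 9).

**Three steps most likely to fail, each with a fallback**

Step 3. The one-flask lithiation, chlorination and methanolysis can lose material to Wurtz-type coupling of 4 with 5 or to self-condensation of the toluate anion. The fallback is a block–brominate–unblock sequence that sets out from compound 9, whose ring bromine already blocks the most nucleophilic ring position. Radical bromination (NBS, AIBN, PhCF3, 80 °C) gives methyl 3-bromo-2-(bromomethyl)-6-methoxy-4-(methoxymethoxy)benzoate F1. NaOMe in MeOH at room temperature converts this to methyl 3-bromo-6-methoxy-4-(methoxymethoxy)-2-(methoxymethyl)benzoate F2. Radical hydrodebromination (Bu3SnH, AIBN, toluene, 90 °C) then removes the aryl bromine, and the sequence comes back to the route at compound 6.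

Step 8. Chloride 8 is a labile, electron-rich benzylic halide, and bromide 11 is crowded and carries an enolisable ketone next to the reacting carbon. The fallback changes the order of bond formation: couple first, acylate afterwards. It sets out from compound 9, which is coupled with the zinc reagent 12 under the same Pd/SPhos Negishi conditions to give methyl 6-methoxy-3-{[2-methoxy-4-(methoxymethoxy)-6-(methoxymethyl)phenyl]methyl}-4-(methoxymethoxy)-2-methylbenzoate F3. LDA at −78 °C then gives methyl 2-(lithiomethyl)-6-methoxy-3-{[2-methoxy-4-(methoxymethoxy)-6-(methoxymethyl)phenyl]methyl}-4-(methoxymethoxy)benzoate F4; the ester-conjugated methyl is far more acidic than the diarylmethane CH2. Acylation with N-methoxy-N-methylacetamide brings the sequence back to the route at compound 13.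

Step 9. Enol-lactonisation of the hindered, electron-rich methyl ester may need acid strong enough to endanger the doubly activated diarylmethane (retro-Friedel–Crafts). The fallback closes the lactone before the coupling, on a small robust molecule, and sets out from compound 11. HCl in MeOH gives methyl 3-bromo-4-hydroxy-6-methoxy-2-(2-oxopropyl)benzoate F5. Forcing acid (TsOH, toluene, 100 °C) closes this to 5-bromo-6-hydroxy-8-methoxy-3-methyl-1H-isochromen-1-one F6. Negishi coupling of this bromophenol with 12 (slow addition, Pd(OAc)2/SPhos, which tolerates the free phenol) gives 6-hydroxy-8-methoxy-5-{[2-methoxy-4-(methoxymethoxy)-6-(methoxymethyl)phenyl]methyl}-3-methyl-1H-isochromen-1-one F7. Mild HCl in MeOH at 40 °C removes the last MOM group, and the sequence comes back to the route at compound 15.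

**Further compounds**
F1 | step 3 | methyl 3-bromo-2-(bromomethyl)-6-methoxy-4-(methoxymethoxy)benzoate | COC(=O)c1c(CBr)c(Br)c(OCOC)cc1OC
F2 | step 3 | methyl 3-bromo-6-methoxy-4-(methoxymethoxy)-2-(methoxymethyl)benzoate | COC(=O)c1c(COC)c(Br)c(OCOC)cc1OC
F3 | step 8 | methyl 6-methoxy-3-{[2-methoxy-4-(methoxymethoxy)-6-(methoxymethyl)phenyl]methyl}-4-(methoxymethoxy)-2-methylbenzoate | COC(=O)c1c(C)c(Cc2c(COC)cc(OCOC)cc2OC)c(OCOC)cc1OC
F4 | step 8 | methyl 2-(lithiomethyl)-6-methoxy-3-{[2-methoxy-4-(methoxymethoxy)-6-(methoxymethyl)phenyl]methyl}-4-(methoxymethoxy)benzoate | [Li]Cc1c(Cc2c(COC)cc(OCOC)cc2OC)c(OCOC)cc(OC)c1C(=O)OC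
F5 | step 9 | methyl 3-bromo-4-hydroxy-6-methoxy-2-(2-oxopropyl)benzoate | COC(=O)c1c(CC(C)=O)c(Br)c(O)cc1OC
F6 | step 9 | 5-bromo-6-hydroxy-8-methoxy-3-methyl-1H-isochromen-1-one | COc1cc(O)c(Br)c2cc(C)oc(=O)c12
F7 | step 9 | 6-hydroxy-8-methoxy-5-{[2-methoxy-4-(methoxymethoxy)-6-(methoxymethyl)phenyl]methyl}-3-methyl-1H-isochromen-1-one | COCOc1cc(COC)c(Cc2c(O)cc(OC)c3c(=O)oc(C)cc23)c(OC)c1
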